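**Assumption:** the target SMILES has no stereocentre and no stereogenic C=C (both prenyl alkenes carry a gem-dimethyl terminus), so eryvarin F is achiral and there is no enantiomer to select. The route makes exactly the constitution given. It is a paper proposal and has not been run.

## Retrosynthetic overview

1. Eryvarin F comes from its 7,4'-bis-MOM ether by one global deprotection.
2. Key disconnection (new reaction): the C3–O(aryl) bond and the pyranone O1–C2 bond are formed together by annulating an o-hydroxyaryl enaminone with a 4-alkoxy-o-benzoquinone. The quinone serves as an "ArO⁺" synthon, and its second oxygen becomes the 2'-OH.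
3. The enaminone comes from the acetophenone and DMF-DMA; both prenyl C–C bonds come from a double Suzuki–Miyaura coupling of a 3,5-diiodide made from 2,4-dihydroxyacetophenone.
4. The o-quinone comes from a catechol, made by Dakin oxidation of 4-O-MOM-2,4-dihydroxybenzaldehyde.
5. Ring order: rings A and B are purchased; the pyranone ring C is formed last, in the key step.

Compounds are numbered in order of first appearance in the forward route.

## Route

**Step 1**
Reactants: 1, 2,4-dihydroxyacetophenone
Product: 2, 1-(2,4-dihydroxy-3,5-diiodophenyl)ethanone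
Conditions: NIS (2.2 equiv), TsOH (10 mol %), MeCN, 0 °C → rt
Reagents that add atoms: N-iodosuccinimide, O=C1CCC(=O)N1I
Why: Electrophilic aromatic iodination occurs at C3 and C5, the only positions ortho/para to both hydroxyls; C6 is meta to both and deactivated by the acyl group.

**Step 2**
Reactants: 2, 1-(2,4-dihydroxy-3,5-diiodophenyl)ethanone
Product: 3, 1-[2-hydroxy-3,5-diiodo-4-(methoxymethoxy)phenyl]ethanone
Conditions: MOMCl (1.1 equiv), i-Pr2NEt, CH2Cl2, 0 °C → rt
Reagents that add atoms: chloromethyl methyl ether, COCCl
Why: Chemoselective O-alkylation (Williamson type) of the acidic, non-chelated 4-OH; the 2-OH is held in an intramolecular hydrogen bond to the ketone and stays free.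

**Step 3**
Reactants: 3, 1-[2-hydroxy-3,5-diiodo-4-(methoxymethoxy)phenyl]ethanone
Product: 4, 1-[2-hydroxy-4-(methoxymethoxy)-3,5-bis(3-methylbut-2-en-1-yl)phenyl]ethanone
Conditions: prenylBpin (3 equiv), Pd(dppf)Cl2·CH2Cl2 (10 mol %), K3PO4, THF/H2O, 70 °C
Reagents that add atoms: prenylboronic acid pinacol ester, CC(C)=CCB1OC(C)(C)C(C)(C)O1
Why: Double Suzuki–Miyaura coupling of the two aryl iodides; reductive elimination at the less hindered CH2 terminus of the prenyl–Pd intermediate gives the linear prenyl groups, and the ketone, MOM ether and phenoxide are tolerated.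

**Step 4**
Reactants: 4, 1-[2-hydroxy-4-(methoxymethoxy)-3,5-bis(3-methylbut-2-en-1-yl)phenyl]ethanone
Product: 5, (E)-3-(dimethylamino)-1-[2-hydroxy-4-(methoxymethoxy)-3,5-bis(3-methylbut-2-en-1-yl)phenyl]prop-2-en-1-one
Conditions: DMF-DMA (3 equiv), toluene, 90 °C
Reagents that add atoms: N,N-dimethylformamide dimethyl acetal, COC(OC)N(C)C
Why: Aminomethylenation (condensation) of the methyl ketone gives the thermodynamic E-enaminone; the 7-O is MOM-protected so DMF-DMA cannot methylate it, and the chelated 2-OH is retained.

**Step 5**
Reactants: 6, 2,4-dihydroxybenzaldehyde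
Product: 7, 2-hydroxy-4-(methoxymethoxy)benzaldehyde
Conditions: MOMCl (1.05 equiv), K2CO3, acetone, 0 °C → rt
Reagents that add atoms: chloromethyl methyl ether, COCCl
Why: Selective alkylation of the 4-OH, because the 2-OH is hydrogen-bonded to the aldehyde.

**Step 6**
Reactants: 7, 2-hydroxy-4-(methoxymethoxy)benzaldehyde
Product: 8, 4-(methoxymethoxy)benzene-1,2-diol
Conditions: 30 % H2O2, aq NaOH, THF/H2O, 0 °C → rt, N2; NaH2PO4/Na2S2O4 work-up
Reagents that add atoms: hydrogen peroxide, OO
Why: Dakin oxidation — the ortho-hydroxyl promotes aryl migration in the peroxide adduct and the aryl formate hydrolyses in situ; the MOM ether is base-stable.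

**Step 7**
Reactants: 8, 4-(methoxymethoxy)benzene-1,2-diol
Product: 9, 4-(methoxymethoxy)cyclohexa-3,5-diene-1,2-dione (4-MOM-oxy-o-benzoquinone), filtered and used at once as a solution
Conditions: Ag2O, Na2SO4, CH2Cl2, 0 °C, dark, 30 min
Reagents that add atoms: none
Why: Neutral, anhydrous two-electron oxidation of a catechol to the o-quinone, which the acid-labile MOM group survives.

**Step 8 (proposed new reaction)**
Reactants: 5, the enaminone from Step 4; 9, 4-(methoxymethoxy)-o-benzoquinone (1.3 equiv)
Product: 10, 3-[2-hydroxy-4-(methoxymethoxy)phenoxy]-7-(methoxymethoxy)-6,8-bis(3-methylbut-2-en-1-yl)-4H-chromen-4-one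
Conditions: toluene/CH2Cl2, 4 Å MS, −20 °C → rt, dark; then AcOH (3 equiv), 35 °C
Reagents that add atoms: none
Why: Proposed new method: a redox-neutral aryloxylative annulation in which the nucleophilic α-carbon of the enaminone adds to the O=C–C=O heterodiene of 9 (inverse-electron-demand oxa-Diels–Alder or its stepwise polar equivalent), bonding to the oxygen para to OMOM because the charge then develops on the oxygen meta to OMOM, the better-stabilised phenoxide; the resulting 2-(dimethylamino)-3-aroyl-2,3-dihydro-1,4-benzodioxine ionises at the N,O-aminal under AcOH, the A-ring 2-OH closes on the iminium carbon, and loss of Me2NH (trapped as its acetate) gives the γ-pyrone with the C3–O bond and the free 2'-OH in place; the closest known reaction types are enamine or enol ether + o-quinone [4+2] cycloadditions to 1,4-benzodioxanes, o-quinone methide + enaminone oxa-[4+2]/amine elimination, and electrophile-triggered cyclisation of o-hydroxyaryl enaminones to 3-substituted chromones; no stereocentre is formed.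

**Step 9**
Reactants: 10, the bis-MOM chromone from Step 8
Product: 11, eryvarin F, 3-(2,4-dihydroxyphenoxy)-7-hydroxy-6,8-bis(3-methylbut-2-en-1-yl)-4H-chromen-4-one
Conditions: 3 M aq HCl, MeOH/THF, 50 °C
Reagents that add atoms: none
Why: Acid-catalysed acetal hydrolysis removes both aryl MOM ethers; the chromone and diaryl-type ether are acid-stable, and dilute HCl in methanol is mild enough to leave ortho-prenyl phenols uncyclised.

## Compound list

1 | 2,4-dihydroxyacetophenone | CC(=O)c1ccc(O)cc1O | starting material
2 | 1-(2,4-dihydroxy-3,5-diiodophenyl)ethanone | CC(=O)c1cc(I)c(O)c(I)c1O | intermediate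
3 | 1-[2-hydroxy-3,5-diiodo-4-(methoxymethoxy)phenyl]ethanone | CC(=O)c1cc(I)c(OCOC)c(I)c1O | intermediate
4 | 1-[2-hydroxy-4-(methoxymethoxy)-3,5-bis(3-methylbut-2-en-1-yl)phenyl]ethanone | CC(=O)c1cc(CC=C(C)C)c(OCOC)c(CC=C(C)C)c1O | intermediate
5 | (E)-3-(dimethylamino)-1-[2-hydroxy-4-(methoxymethoxy)-3,5-bis(3-methylbut-2-en-1-yl)phenyl]prop-2-en-1-one | CN(C)/C=C/C(=O)c1cc(CC=C(C)C)c(OCOC)c(CC=C(C)C)c1O | intermediate
6 | 2,4-dihydroxybenzaldehyde | O=Cc1ccc(O)cc1O | starting material
7 | 2-hydroxy-4-(methoxymethoxy)benzaldehyde | COCOc1ccc(C=O)c(O)c1 | intermediate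
8 | 4-(methoxymethoxy)benzene-1,2-diol | COCOc1ccc(O)c(O)c1 | intermediate
9 | 4-(methoxymethoxy)cyclohexa-3,5-diene-1,2-dione | COCOC1=CC(=O)C(=O)C=C1 | intermediate
10 | 3-[2-hydroxy-4-(methoxymethoxy)phenoxy]-7-(methoxymethoxy)-6,8-bis(3-methylbut-2-en-1-yl)-4H-chromen-4-one | COCOc1ccc(Oc2coc3c(CC=C(C)C)c(OCOC)c(CC=C(C)C)cc3c2=O)c(O)c1 | intermediate
11 | eryvarin F | CC(C)=CCc1cc2c(=O)c(Oc3ccc(O)cc3O)coc2c(CC=C(C)C)c1O | target

## Summary

**Total steps:** 9
**Longest linear sequence:** 6 (Steps 1, 2, 3, 4, 8, 9)

**Three steps most likely to fail**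

1. **Step 8 (proposed new annulation).** Risks are C-attack of the enaminone on the quinone ring (Nenitzescu-type C–C bond at C5, or displacement of OMOM at C4), bonding to the wrong quinone oxygen (giving the 2-hydroxy-5-MOM-oxy-phenoxy isomer), and consumption of the quinone by liberated Me2NH.
   Fallback (known chemistry, different bond construction): make the C3–O bond as an α-aryloxy ketone and close the ring classically.
   - MOM-protect the 2-OH of 4 (NaH, MOMCl).
   - Convert to the α-diazoketone by detrifluoroacetylative diazo transfer (LiHMDS/CF3CO2CH2CF3, then MsN3/Et3N).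
   - Rh2(OAc)4-catalysed O–H insertion into 2,4-bis(methoxymethoxy)phenol (from 6 by bis-MOM protection and Baeyer–Villiger/Dakin oxidation).
   - DMF-DMA to the α-aryloxy enaminone, then HCl/MeOH, which removes all MOM groups and cyclises to eryvarin F.

2. **Step 3 (double Suzuki prenylation).** Risks are a sluggish second coupling at the doubly ortho-substituted C3, formation of branched (1,1-dimethylallyl) isomers, and protodeiodination.
   Fallback: drop the cross-coupling and install each prenyl by aromatic Claisen rearrangement of a 1,1-dimethylallyl aryl ether. Starting from 1: O-alkylate with 2-methylbut-3-yn-2-yl trifluoroacetate (CuCl2, DBU), semi-hydrogenate (Lindlar), heat; then repeat for the second ortho position. The [3,3] shift can only give the linear prenyl group.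

3. **Step 9 (final acidic deprotection).** The risk is acid-promoted cyclisation of the 7-OH onto a flanking prenyl group to give a 2,2-dimethylchroman.
   Fallback: change the protecting-group plan so the last step is neutral. Run Step 3 on unprotected 2, O-allylate the 4-OH (allyl bromide, K2CO3), use 4-(allyloxy)-1,2-benzoquinone in Step 8 (from 6 by 4-O-allylation, Dakin oxidation and Ag2O), and finish with Pd(PPh3)4/morpholine deallylation.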